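**Assumptions**
- The target is drawn as the Z‑enol of the curcumin β‑diketone. The keto/enol tautomers interconvert, so isolating the enol is equivalent.
- The chiral ligand enantiomers (Trost ligand in Step 5, Josiphos in Step 14) and the ketoreductase variant (Step 11) are chosen by a small test reaction to give the configurations shown.
- Abbreviation: ArO = 4‑(1,3‑dioxolan‑2‑yl)‑2‑methoxyphenoxy, i.e. vanillin with its aldehyde masked as the ethylene acetal and the phenol oxygen attached to the ring.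

## Retrosynthetic overview
1. The curcumin unit of 23 comes from a Pabon boron‑mediated Knoevenagel condensation of feruloylacetone 22 (vanillin 1 + acetylacetone 21) with the aryl aldehyde 20.
2. Aldehyde 20 comes from an enone side chain built from a Weinreb amide and isobutenyl Grignard. The C7 methyl stereocentre is set by Cu/Josiphos conjugate addition to an enoate, which is made by cross‑metathesis of a C1 vinyl group.
3. The C1 vinyl group, trans to the aryl ether, comes from cuprate addition to a γ‑aryloxy enone. The methyl‑bearing alkene comes from α′‑methylation and then dehydrogenation. The C3 alcohol comes from a ketoreductase.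
4. The γ‑aryloxy enone comes from Pd‑catalysed desymmetrization of a meso ene‑diol biscarbonate (1,3‑cyclohexadiene + ¹O₂) with acetal‑protected vanillin. The only carbocycle is present from the start, so no ring is closed late; both aromatic rings come from vanillin.

## Route

**Step 1**
Reactants: 1 vanillin
Product: 2 2‑(4‑hydroxy‑3‑methoxyphenyl)‑1,3‑dioxolane
Conditions: HOCH₂CH₂OH, TsOH (cat.), PhMe, Dean–Stark, reflux
Reagents that add atoms: ethylene glycol, OCCO
Why: Acetalization masks the aldehyde so it survives the Grignard, cuprate, LDA and Pd steps; the phenol stays free for the allylic etherification.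

**Step 2**
Reactants: 3 cyclohexa‑1,3‑diene
Product: 4 2,3‑dioxabicyclo[2.2.2]oct‑5‑ene
Conditions: O₂, Rose Bengal, hν (visible), MeOH, 0 °C
Reagents that add atoms: O₂, O=O
Why: Singlet‑oxygen [4+2] cycloaddition gives the endoperoxide, which is achiral.

**Step 3**
Reactants: 4 endoperoxide
Product: 5 cis‑cyclohex‑2‑ene‑1,4‑diol (meso)
Conditions: thiourea, MeOH, rt
Reagents that add atoms: none
Why: Thiourea reduces the O–O bond, giving the cis‑1,4‑diol (achiral, meso).

**Step 4**
Reactants: 5 cis‑diol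
Product: 6 cis‑cyclohex‑2‑ene‑1,4‑diyl bis(methyl carbonate) (meso)
Conditions: ClCO₂Me, pyridine, DMAP (cat.), CH₂Cl₂, 0 °C → rt
Reagents that add atoms: methyl chloroformate, ClC(=O)OC
Why: Carbonylation of both hydroxyls gives the symmetric π‑allyl precursor needed for desymmetrization.

**Step 5**
Reactants: 6 biscarbonate; 2 phenol
Product: 7 (1R,4S)‑cis‑4‑ArO‑cyclohex‑2‑en‑1‑yl methyl carbonate
Conditions: Pd₂(dba)₃·CHCl₃ (2.5 mol %), (R,R)‑DACH‑phenyl Trost ligand (7.5 mol %), CH₂Cl₂, rt
Reagents that add atoms: none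
Why: Tsuji–Trost desymmetrization (asymmetric allylic etherification): the chiral Pd catalyst ionizes one enantiotopic carbonate, and the phenoxide attacks the anti face of the π‑allyl. This double inversion retains the cis relationship and first fixes absolute configuration (C6‑aryl ether carbon S as an enone, R in the target).

**Step 6**
Reactants: 7
Product: 8 (1R,4S)‑cis‑4‑ArO‑cyclohex‑2‑en‑1‑ol
Conditions: K₂CO₃, MeOH, rt
Reagents that add atoms: none
Why: Methanolysis of the methyl carbonate frees the allylic alcohol without touching the acetal or the stereocentres.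

**Step 7**
Reactants: 8
Product: 9 (4S)‑4‑ArO‑cyclohex‑2‑en‑1‑one
Conditions: activated MnO₂, CH₂Cl₂, rt
Reagents that add atoms: none
Why: Chemoselective allylic oxidation removes the C1 stereocentre (no longer needed) and leaves the aryloxy‑bearing carbon as the only stereocentre, on a Michael acceptor.

**Step 8**
Reactants: 9
Product: 10 (4S)‑4‑ArO‑6‑methylcyclohex‑2‑en‑1‑one (C6 epimer mixture, trans major)
Conditions: LDA, THF, –78 °C; then MeI, DMPU, –78 → –30 °C
Reagents that add atoms: methyl iodide, CI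
Why: Kinetic α′‑enolate alkylation places the future C4 methyl regiospecifically; the new stereocentre is later destroyed by dehydrogenation.

**Step 9**
Reactants: 10
Product: 11 (4S,5R)‑4‑ArO‑2‑methyl‑5‑vinylcyclohexan‑1‑one (C2 epimers)
Conditions: CH₂=CHMgBr, CuBr·SMe₂, THF/Me₂S, –78 → –40 °C; aq. NH₄Cl
Reagents that add atoms: vinylmagnesium bromide, C=C[Mg]Br
Why: Cuprate 1,4‑addition to a 4‑alkoxy/aryloxy cyclohexenone occurs anti to the γ‑substituent, giving the trans relationship between C1‑vinyl and C6‑OAr (C1 = R).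

**Step 10**
Reactants: 11
Product: 12 (4R,5R)‑4‑ArO‑2‑methyl‑5‑vinylcyclohex‑2‑en‑1‑one
Conditions: TMSCl, Et₃N, DMF, 90 °C; then Pd(OAc)₂, MeCN, rt
Reagents that add atoms: none
Why: Thermodynamic silyl enol ether formation towards the methyl‑bearing carbon, then Saegusa–Ito oxidation, gives the 2‑methylenone (C4=C5). The C1 and C6 stereocentres are not α to the carbonyl and are untouched.

**Step 11**
Reactants: 12
Product: 13 (1S,4R,5R)‑4‑ArO‑2‑methyl‑5‑vinylcyclohex‑2‑en‑1‑ol
Conditions: ketoreductase (NADPH‑dependent alcohol dehydrogenase, oxidoreductase class; Prelog‑type variant), NADP⁺ (cat.), i‑PrOH (10 % v/v, cofactor recycling), KPi pH 7, DMSO (10 %), 30 °C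
Reagents that add atoms: none
Why: Enzyme‑controlled hydride delivery to the Re face gives the (S)‑allylic alcohol cis to OAr (C3 = S); the enzyme, not the weak substrate bias, sets this centre, and pH 7 keeps the acetal intact.

**Step 12**
Reactants: 13
Product: 14 TBS ether of 13
Conditions: TBSCl, imidazole, DMAP (cat.), DMF, 40 °C
Reagents that add atoms: tert‑butyldimethylsilyl chloride, CC(C)(C)[Si](C)(C)Cl
Why: Silylation protects the alcohol against the Grignard steps; TBSCl/imidazole is used instead of TBSOTf because triflate/base combinations can cleave aryl acetals.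

**Step 13**
Reactants: 14
Product: 15 ethyl (E)‑3‑[(1R,2R,5S)‑2‑ArO‑5‑OTBS‑4‑methylcyclohex‑3‑en‑1‑yl]acrylate
Conditions: ethyl acrylate (10 equiv), Hoveyda–Grubbs II (5 mol %), CH₂Cl₂, 40 °C
Reagents that add atoms: ethyl acrylate, C=CC(=O)OCC
Why: Cross‑metathesis is selective for the monosubstituted vinyl group, giving the E‑enoate; the trisubstituted ring alkene is inert.

**Step 14**
Reactants: 15
Product: 16 ethyl (3S)‑3‑[(1R,2R,5S)‑2‑ArO‑5‑OTBS‑4‑methylcyclohex‑3‑en‑1‑yl]butanoate
Conditions: MeMgBr, CuBr·SMe₂ (5 mol %), (R,S)‑Josiphos (6 mol %), t‑BuOMe, –75 °C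
Reagents that add atoms: methylmagnesium bromide, C[Mg]Br
Why: Cu/Josiphos asymmetric conjugate addition of a Grignard reagent to an E‑enoate; the ligand controls the new C7 methyl stereocentre (S) over the adjacent ring centre.

**Step 15**
Reactants: 16
Product: 17 N‑methoxy‑N‑methyl Weinreb amide of 16
Conditions: MeNH(OMe)·HCl, i‑PrMgCl, THF, –20 → 0 °C
Reagents that add atoms: N,O‑dimethylhydroxylamine hydrochloride, CONC.Cl
Why: Magnesium amide exchange converts the ester to a Weinreb amide, which stops at the ketone stage in the next step; C7 is β to the carbonyl and cannot epimerize.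

**Step 16**
Reactants: 17
Product: 18 (6S)‑6‑[(1R,2R,5S)‑2‑ArO‑5‑OTBS‑4‑methylcyclohex‑3‑en‑1‑yl]‑2‑methylhept‑2‑en‑4‑one
Conditions: 2‑methylprop‑1‑enylmagnesium bromide, THF, 0 °C
Reagents that add atoms: 2‑methylprop‑1‑en‑1‑ylmagnesium bromide, CC(C)=C[Mg]Br
Why: Weinreb ketone synthesis builds the C9 ketone with the C10=C11 enone directly, without a deconjugating or over‑addition pathway.

**Step 17**
Reactants: 18
Product: 19 free C3 alcohol
Conditions: TBAF, AcOH (1:1), THF, rt → 40 °C
Reagents that add atoms: none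
Why: Buffered fluoride removes the silyl group without base‑mediated damage to the enone or the allylic aryl ether.

**Step 18**
Reactants: 19
Product: 20 3‑methoxy‑4‑{[(1R,4S,6R)‑4‑hydroxy‑3‑methyl‑6‑[(2S)‑6‑methyl‑4‑oxohept‑5‑en‑2‑yl]cyclohex‑2‑en‑1‑yl]oxy}benzaldehyde
Conditions: I₂ (10 mol %), acetone/H₂O (20:1), rt → 40 °C
Reagents that add atoms: water, O
Why: Iodine‑catalysed, near‑neutral acetal exchange and hydrolysis unmasks the aldehyde while sparing the acid‑labile allylic ether and allylic alcohol.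

**Step 19**
Reactants: 1 vanillin; 21 acetylacetone
Product: 22 feruloylacetone
Conditions: B₂O₃, B(OBu)₃, n‑BuNH₂ (cat.), EtOAc, 40 → 80 °C; then 0.4 M HCl (aq.), 60 °C
Reagents that add atoms: none
Why: Pabon condensation through the acetylacetone boron complex, which protects the central carbon so that only the terminal methyl condenses; excess 21 (2 equiv) limits bis‑condensation to curcumin.

**Step 20**
Reactants: 22 feruloylacetone; 20 aldehyde
Product: 23 bisabolocurcumin ether
Conditions: 22 + B₂O₃, EtOAc, 40 °C; then 20, B(OBu)₃, n‑BuNH₂ (cat.), 60 °C; then 10 % aq. AcOH, 50 °C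
Reagents that add atoms: none
Why: Boron‑templated Knoevenagel condensation forms the second (E)‑enone and the boron‑chelated Z‑enol; the mild aqueous acid releases boron without ionizing the allylic ether.

## Compound list

| # | Name | SMILES | Role |
|---|---|---|---|
| 1 | Vanillin | COc1cc(C=O)ccc1O | starting material |
| 2 | 2‑(4‑Hydroxy‑3‑methoxyphenyl)‑1,3‑dioxolane | COc1cc(C2OCCO2)ccc1O | intermediate |
| 3 | Cyclohexa‑1,3‑diene | C1=CC=CCC1 | starting material |
| 4 | 2,3‑Dioxabicyclo[2.2.2]oct‑5‑ene | C1CC2C=CC1OO2 | intermediate |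
| 5 | cis‑Cyclohex‑2‑ene‑1,4‑diol (meso, 1R,4S) | O[C@H]1C=C[C@@H](O)CC1 | intermediate |
| 6 | cis‑Cyclohex‑2‑ene‑1,4‑diyl bis(methyl carbonate) (meso) | COC(=O)O[C@H]1C=C[C@@H](OC(=O)OC)CC1 | intermediate |
| 7 | (1R,4S)‑cis‑4‑ArO‑cyclohex‑2‑en‑1‑yl methyl carbonate | COC(=O)O[C@H]1C=C[C@@H](Oc2ccc(C3OCCO3)cc2OC)CC1 | intermediate |
| 8 | (1R,4S)‑cis‑4‑ArO‑cyclohex‑2‑en‑1‑ol | O[C@H]1C=C[C@@H](Oc2ccc(C3OCCO3)cc2OC)CC1 | intermediate |
| 9 | (4S)‑4‑ArO‑cyclohex‑2‑en‑1‑one | O=C1C=C[C@@H](Oc2ccc(C3OCCO3)cc2OC)CC1 | intermediate |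
| 10 | (4S)‑4‑ArO‑6‑methylcyclohex‑2‑en‑1‑one (C6 epimers) | O=C1C=C[C@@H](Oc2ccc(C3OCCO3)cc2OC)CC1C | intermediate |
| 11 | (4S,5R)‑4‑ArO‑2‑methyl‑5‑vinylcyclohexan‑1‑one (C2 epimers) | COc1cc(C2OCCO2)ccc1O[C@H]3CC(C)C(=O)C[C@@H]3C=C | intermediate |
| 12 | (4R,5R)‑4‑ArO‑2‑methyl‑5‑vinylcyclohex‑2‑en‑1‑one | COc1cc(C2OCCO2)ccc1O[C@H]3C=C(C)C(=O)C[C@@H]3C=C | intermediate |
| 13 | (1S,4R,5R)‑4‑ArO‑2‑methyl‑5‑vinylcyclohex‑2‑en‑1‑ol | COc1cc(C2OCCO2)ccc1O[C@H]3C=C(C)[C@@H](O)C[C@@H]3C=C | intermediate |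
| 14 | TBS ether of 13 | COc1cc(C2OCCO2)ccc1O[C@H]3C=C(C)[C@@H](O[Si](C)(C)C(C)(C)C)C[C@@H]3C=C | intermediate |
| 15 | Ethyl (E)‑3‑[(1R,2R,5S)‑2‑ArO‑5‑OTBS‑4‑methylcyclohex‑3‑en‑1‑yl]acrylate | COc1cc(C2OCCO2)ccc1O[C@H]3C=C(C)[C@@H](O[Si](C)(C)C(C)(C)C)C[C@@H]3/C=C/C(=O)OCC | intermediate |
| 16 | Ethyl (3S)‑3‑[(1R,2R,5S)‑2‑ArO‑5‑OTBS‑4‑methylcyclohex‑3‑en‑1‑yl]butanoate | COc1cc(C2OCCO2)ccc1O[C@H]3C=C(C)[C@@H](O[Si](C)(C)C(C)(C)C)C[C@@H]3[C@@H](C)CC(=O)OCC | intermediate |
| 17 | Weinreb amide of 16 | COc1cc(C2OCCO2)ccc1O[C@H]3C=C(C)[C@@H](O[Si](C)(C)C(C)(C)C)C[C@@H]3[C@@H](C)CC(=O)N(C)OC | intermediate |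
| 18 | (6S)‑6‑[(1R,2R,5S)‑2‑ArO‑5‑OTBS‑4‑methylcyclohex‑3‑en‑1‑yl]‑2‑methylhept‑2‑en‑4‑one | COc1cc(C2OCCO2)ccc1O[C@H]3C=C(C)[C@@H](O[Si](C)(C)C(C)(C)C)C[C@@H]3[C@@H](C)CC(=O)C=C(C)C | intermediate |
| 19 | Free C3 alcohol of 18 | COc1cc(C2OCCO2)ccc1O[C@H]3C=C(C)[C@@H](O)C[C@@H]3[C@@H](C)CC(=O)C=C(C)C | intermediate |
| 20 | Aryl aldehyde 20 (see Step 18 for name) | COc1cc(C=O)ccc1O[C@H]3C=C(C)[C@@H](O)C[C@@H]3[C@@H](C)CC(=O)C=C(C)C | intermediate |
| 21 | Acetylacetone (pentane‑2,4‑dione) | CC(=O)CC(C)=O | starting material |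
| 22 | Feruloylacetone, (E)‑6‑(4‑hydroxy‑3‑methoxyphenyl)hex‑5‑ene‑2,4‑dione | COc1cc(/C=C/C(=O)CC(C)=O)ccc1O | intermediate |
| 23 | Bisabolocurcumin ether | COc1cc(/C=C/C(=O)/C=C(O)/C=C/c2ccc(O[C@H]3C=C(C)[C@@H](O)C[C@@H]3[C@@H](C)CC(=O)C=C(C)C)c(OC)c2)ccc1O | target |

**Step count:** 20 steps in total; the longest linear sequence is 18 steps (Steps 2–18 and 20, starting from cyclohexa‑1,3‑diene).

## Three steps most likely to fail

1. **Step 10, regioselective dehydrogenation.** The 2‑methyl ketone could enolize toward C2, or the vinyl group could be attacked by Pd(II).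
   - Fallback (changes the approach): omit the α′‑methyl (Step 8) and dehydrogenate the unmethylated ketone, separating the minor regioisomer. Then install the methyl late by α‑iodination (I₂, pyridine) and Pd‑catalysed methylation (MeB(OH)₂ or Me₃Al).

2. **Step 11, ketoreductase reduction of a hindered 2‑methylenone.** The enzyme may be inactive, or may give the wrong C3 epimer.
   - Fallback (changes the approach): Luche reduction (NaBH₄/CeCl₃) gives mainly the trans alcohol. Mitsunobu inversion with p‑nitrobenzoic acid followed by K₂CO₃/MeOH then gives the cis (3S) alcohol 13.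

3. **Step 14, Cu/Josiphos conjugate addition to a β‑secondary‑alkyl enoate.** The ee or dr at C7 may be low because of the adjacent ring centre.
   - Fallback (changes the approach): convert the C1 vinyl group of 14 into the methyl ketone (O₃; then MeMgBr; then DMP). Then run a Horner–Wadsworth–Emmons reaction to give the β‑methyl enoate and set C7 by enzymatic reduction of that enoate with an ene‑reductase (Old Yellow Enzyme class), or by Ir‑catalysed asymmetric hydrogenation.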